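All runs are calculated for substances that don't exist, noise included.

In this closed, stirred vessel the substrate hardly moves over the runs so far, so reckon the small loss and not the large remainder.

| flask | substrate | base | solid reagent | remark | time |
|---|---|---|---|---|---|
| oak | 0.12 M | 0.0080 M | 0.108 M | run made earlier |  |
| ash | 0.12 M | 0.018 M | 0.108 M | run made earlier |  |
| alpha | 0.12 M | 0.0240 M | 0.108 M |  | 6.0 h |
| epsilon | 0.12 M | 0.0120 M | 0.108 M |  | 6.0 h |

- oak (time / h: isomer of the product / %, substrate / %, target / %): 0.250: 0, 99.7, 0; 0.500: 0.8, 99.9, 0.5; 1.33: 0.9, 99.5, 0.4; 3.00: 1.3, 97.5, 1.4
- ash (time / h: isomer of the product / %, substrate / %, target / %): 0.417: 0, 99.8, 0.2; 1.00: 0.2, 99.1, 0; 2.00: 0.7, 98.5, 1.2; 3.00: 1.5, 97.6, 1.1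

(readings scatter by 0.3 percentage points)

- solid, in amounts per volume of the solution: solid reagent
- at the start none of the solid reagent is in solution

* which of these there is most of at the end, counted by the substrate in it, alpha (substrate / target / isomer of the product)
* which of these there is most of at the end, counted by the substrate in it, epsilon (substrate / target / isomer of the product)
* amount of the one of these that there is most of at the end, in percent of the substrate charged, alpha
* amount of the one of these that there is most of at the end, in percent of the substrate charged, epsilon

Take the early loss, the mean fraction of the substrate charge gone at 3.00 h in oak and ash: 2.45%. Oak and ash differ in base, yet their losses of 2.50% and 2.40% differ by less than the scatter of 0.3 percentage points, so you can carry this one figure to epsilon, whose base lies between theirs; for alpha, whose base is higher than in either run, it is an extrapolation.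

Now take two extremes. If the loss runs steadily, 6.0 h gives 4.90%. If it grows with the square of time, 6.0 h gives 9.80%. The readings won't choose between them: oak goes from 0.500% at 1.33 h to its final loss, close to the square, while ash goes from 0.900% at 1.00 h to its final loss, closer to steady. My reckoning takes the middle and leaves 92.6% as substrate in both flasks.

The forecast also names substrate for both, with 92% (80% to 96%) in alpha and 93% (85% to 96%) in epsilon. Its ground: “the rate barely depends on base over this range”.

The flask gives substrate as the largest share in both, 93.9% in alpha and 93.5% in epsilon, within the forecast's ranges. Epsilon's loss of 6.50% lies between your two extremes.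

    substrate + partner + released group → target + 2 released group (k = 16.0 /M²/min)
    substrate + partner → target + released group (k = 0.00190 /M/min)
    base + released group ⇌ salt, settled at all times (K = 44000 /M)
    target ⇌ isomer of the product (K = 0.920, k = 0.260 /min)
    released group → by-product carried off (k = 0.0480 /min)
    solid reagent ⇌ partner, rate k6*(cs6 - [partner]) while solid is left; crystals form when [partner] > cs6 (solubility = 0.110 M, k = 0.0170 /min)

In epsilon the direct step used substrate 230 times as fast as the autocatalytic step at 0.661 h, and 3.0 times as fast at 6.00 h. Watch that gap narrow: at the later time epsilon still holds 93.5% substrate.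

Read epsilon at 25 h and the early loss gives 20.4% if steady and 170% if squared, which exceeds the charge. At that reading epsilon holds 27.7% substrate, and target leads at 37.7%.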